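**Plan**
- The target's 2-methylcyclopent-2-enone (C1–C5, with the C3 ketone, the C4 methyl and C4=C5) is fused at C1/C5 to the seven-membered ring, and the methyl-bearing C10 sits next to C1. This is the unit that a 4-methyl cross-conjugated cyclohexadienone gives on irradiation in aqueous acid, so the retrosynthesis cuts C1–C5 and rejoins C5–C10, after first cutting the C8 ester and replacing C10–H by C10–OH.
- The resulting 10-epi-eudesma-1,4-dien-3-one is cut at C1–C10 and C4=C5 (Robinson annulation with ethyl vinyl ketone), at C7–C11 (conjugate addition of isopropenyl) and at C10–CH3 (enolate methylation), back to 4,4-ethylenedioxycyclohex-2-enone, whose masked ketone becomes C8.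
- Forward: ring B is substituted first, ring A is annulated onto it, C1–C2 is dehydrogenated, and light then closes the five-membered ring and enlarges ring B to the seven-membered ring. C10 is deoxygenated by dehydration and hydrogenation, and the C8 methacrylate is attached last.
- Stereochemistry: C7 comes from the rhodium/(R)-BINAP addition. The angular methyl trans to the C7 group comes from axial Michael addition, and C8 from hydride attack anti to the C7 group. C1 comes from the photorearrangement (relayed from C10), and the final C10 from hydrogenation on the face away from the C7 and C8 groups.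

Key step: step 10

Assumption: the sense of induction in step 2 is taken from the established 2-cyclohexenone model for rhodium/BINAP additions; bicyclic compounds carry eudesmane or guaiane numbers, and β denotes the face of the C7 side chain.

**Step 1**
Reactants: 1 1,4-dioxaspiro[4.5]dec-6-en-8-one
Product: 2 (±)-9-methyl-1,4-dioxaspiro[4.5]dec-6-en-8-one
Conditions: LiN(i-Pr)2, THF, −78 °C; MeI, −78 → 0 °C
Reagents that add atoms: iodomethane, CI
Why: The γ carbon of this enone is the quaternary ketal carbon, so kinetic deprotonation can only give the cross-conjugated α′ lithium dienolate, whose C-methylation (enolate alkylation) is routine; the new centre is racemic and is left unassigned because it becomes an enolate carbon in step 4.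

**Step 2**
Reactants: 2 (±)-9-methyl-1,4-dioxaspiro[4.5]dec-6-en-8-one; 3 isopropenylboronic acid pinacol ester
Product: 4 (6R)-9-methyl-6-(prop-1-en-2-yl)-1,4-dioxaspiro[4.5]decan-8-one (both C9 epimers)
Conditions: [RhCl(cod)]2 (3 mol %), (R)-BINAP (7 mol %), aq KOH (0.5 equiv), 1,4-dioxane, 50 °C
Reagents that add atoms: none
Why: This is a Hayashi–Miyaura rhodium-catalysed asymmetric 1,4-addition of an alkenylboron reagent to a cyclohexenone; by analogy with 2-cyclohexenone, where (R)-BINAP gives the (R)-3-substituted ketone, the isopropenyl group should enter the same enone face and set the (6R) centre (the future C7) under ligand control for both enantiomers of 2, whose α′ centre in any case epimerises under the basic conditions.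

**Step 3**
Reactants: 4 (6R)-9-methyl-6-(prop-1-en-2-yl)-1,4-dioxaspiro[4.5]decan-8-one
Product: 5 (6R)-6-(2-hydroxypropan-2-yl)-9-methyl-1,4-dioxaspiro[4.5]decan-8-one (both C9 epimers)
Conditions: Co(acac)2 (20 mol %), PhSiH3, O2 (1 atm), i-PrOH, 20 °C
Reagents that add atoms: dioxygen, O=O
Why: In this Mukaiyama hydration a cobalt hydride transfers a hydrogen atom to the terminal carbon of the 1,1-disubstituted alkene, the tertiary radical is trapped by O2 and the peroxide is reduced by the silane, which should give the Markovnikov tertiary alcohol without touching ketone or ketal and without creating a stereocentre.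

**Step 4**
Reactants: 5 (6R)-6-(2-hydroxypropan-2-yl)-9-methyl-1,4-dioxaspiro[4.5]decan-8-one; 6 ethyl vinyl ketone
Product: 9 8,8-(ethylenedioxy)-11-hydroxy-10-epi-eudesm-4-en-3-one, via diketone 7 (not isolated), via ketol 8 (not isolated)
Conditions: KOH (0.3 equiv), EtOH, −10 → 20 °C; then 75 °C
Reagents that add atoms: none
Why: This is a Robinson annulation (Michael addition of the more substituted potassium enolate, intramolecular aldol reaction, base-induced dehydration) in which the enolate should be attacked axially through a chair-like transition state on the half-chair that keeps the large hydroxyisopropyl group equatorial, which puts the new chain cis to that group and the angular methyl trans to it, as is known for dihydrocarvone giving 10-epi-α-cyperone; the ketal offers one oxygen to either chair-like trajectory and so should not change the preference.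

**Step 5**
Reactants: 9 8,8-(ethylenedioxy)-11-hydroxy-10-epi-eudesm-4-en-3-one
Product: 10 11-hydroxy-10-epi-eudesm-4-ene-3,8-dione
Conditions: 1 M aq HCl (cat.), THF, 20 °C
Reagents that add atoms: water, O
Why: Acid-catalysed acetal hydrolysis unmasks the C8 ketone, and in dilute acid at 20 °C enolisation towards C7 should be slow enough to keep the C7 configuration while the tertiary alcohol and the enone are not affected.

**Step 6**
Reactants: 10 11-hydroxy-10-epi-eudesm-4-ene-3,8-dione
Product: 11 8β,11-dihydroxy-10-epi-eudesm-4-en-3-one
Conditions: LiBH(s-Bu)3 (1.2 equiv), THF, −78 °C; aq NH4Cl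
Reagents that add atoms: none
Why: In this hindered trialkylborohydride reduction the saturated C8 ketone should react much faster than the tetrasubstituted conjugated C3 ketone, and hydride should attack C8 from the face away from the adjacent C7 side chain (equatorial attack, the axial path being closed by the C1 methylene), which sets the 8β-hydroxyl cis to the side chain.

**Step 7**
Reactants: 11 8β,11-dihydroxy-10-epi-eudesm-4-en-3-one
Product: 12 8β-(tert-butyldimethylsilyloxy)-11-hydroxy-10-epi-eudesm-4-en-3-one
Conditions: TBSOTf (1.1 equiv), 2,6-lutidine, CH2Cl2, −78 °C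
Reagents that add atoms: tert-butyldimethylsilyl trifluoromethanesulfonate, CC(C)(C)[Si](C)(C)OS(=O)(=O)C(F)(F)F
Why: In silyl ether formation a silyl triflate reacts with a secondary alcohol at −78 °C far faster than with a tertiary one, so the C8 hydroxyl should be protected alone and the C11 hydroxyl left free for step 8.

**Step 8**
Reactants: 12 8β-(tert-butyldimethylsilyloxy)-11-hydroxy-10-epi-eudesm-4-en-3-one
Product: 13 11-acetoxy-8β-(tert-butyldimethylsilyloxy)-10-epi-eudesm-4-en-3-one
Conditions: Ac2O, DMAP, Et3N, CH2Cl2, 40 °C
Reagents that add atoms: acetic anhydride, CC(=O)OC(C)=O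
Why: Steglich acylation with DMAP as nucleophilic catalyst is the standard way to acetylate a hindered tertiary alcohol, and the silyl ether and the enone are inert to it.

**Step 9**
Reactants: 13 11-acetoxy-8β-(tert-butyldimethylsilyloxy)-10-epi-eudesm-4-en-3-one
Product: 14 11-acetoxy-8β-(tert-butyldimethylsilyloxy)-10-epi-eudesma-1,4-dien-3-one
Conditions: DDQ (1.5 equiv), 1,4-dioxane, reflux
Reagents that add atoms: none
Why: DDQ dehydrogenation of a 4-en-3-one under neutral conditions proceeds by hydride abstraction from C1 of the 2,4-dienol and should give the cross-conjugated 1,4-dien-3-one, as is known for 4-methyl eudesmenones, with no stereocentre touched.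

**Step 10**
Reactants: 14 11-acetoxy-8β-(tert-butyldimethylsilyloxy)-10-epi-eudesma-1,4-dien-3-one
Product: 15 11-acetoxy-8β-(tert-butyldimethylsilyloxy)-10β-hydroxy-1βH,7αH-guai-4-en-3-one
Conditions: hν (medium-pressure Hg lamp, Pyrex), AcOH–H2O (2:1), 15 °C, Ar
Reagents that add atoms: water, O
Why: Excitation of the dienone and intersystem crossing give a triplet in which the two β carbons C1 and C5 bond, and the resulting bicyclo[3.1.0]hexenone zwitterion (cyclopropane C1–C5–C10) is O-protonated in the acidic medium; water then attacks tertiary C10 while the C5–C10 bond breaks, which restores the C3 ketone and the C4=C5 double bond. The closest known reaction is the santonin to isophotosantonic lactone rearrangement, which is general for 4-methyl eudesma-1,4-dien-3-ones in aqueous acetic acid. The five-membered ring (C1 to C5) closes by the new C1–C5 bond, formed as a three-membered closure across C10, and the seven-membered ring (C1, C5, C6 to C10) is not closed at all but arises from ring B by loss of the C5–C10 bond, a one-carbon ring enlargement. C1 is controlled by the quaternary C10 centre, because C1 keeps its bond to C10 and suprafacial bonding to C5 leaves H1 trans to the C10 methyl, that is on the β face with the C7 and C8 substituents; C10 is controlled by backside attack of water anti to the departing C5, which gives the 10β-hydroxy 10α-methyl arrangement. The step needs the cyclopropane to open towards C10 and not towards spiro or lumiketone products, and this is secured by the C4 methyl group, which localises the positive charge of the hydroxyallyl cation at C4 next to C5, and by the protic nucleophilic medium; the silyl ether, the acetate and the C7 and C8 centres take no part and do not absorb through Pyrex.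

**Step 11**
Reactants: 15 11-acetoxy-8β-(tert-butyldimethylsilyloxy)-10β-hydroxy-1βH,7αH-guai-4-en-3-one
Product: 16 11-acetoxy-8β-(tert-butyldimethylsilyloxy)-1βH,7αH-guaia-4,9-dien-3-one
Conditions: SOCl2, pyridine, CH2Cl2, −20 → 0 °C
Reagents that add atoms: none
Why: The chlorosulfite of the tertiary alcohol undergoes pyridine-induced anti elimination (E2), in which H1 is cis to the C10 oxygen and cannot become antiperiplanar, so the conjugated 1(10)-olefin should not form, while the trans C9 hydrogen gives the more substituted 9-olefin (Saytzeff) and leaves C1 intact.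

**Step 12**
Reactants: 16 11-acetoxy-8β-(tert-butyldimethylsilyloxy)-1βH,7αH-guaia-4,9-dien-3-one
Product: 17 11-acetoxy-8β-(tert-butyldimethylsilyloxy)-1βH,7αH,10αH-guai-4-en-3-one
Conditions: H2 (1 atm), PtO2 (cat.), EtOAc, 20 °C
Reagents that add atoms: none
Why: In this heterogeneous catalytic hydrogenation the trisubstituted C9=C10 bond should be reduced while the tetrasubstituted enone survives, and hydrogen should be delivered to the α face because the β face is covered by the allylic C8 silyloxy group and the C7 acetoxyisopropyl group, which sets H10 α and the methyl β, cis to H1.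

**Step 13**
Reactants: 17 11-acetoxy-8β-(tert-butyldimethylsilyloxy)-1βH,7αH,10αH-guai-4-en-3-one
Product: 18 11-acetoxy-8β-hydroxy-1βH,7αH,10αH-guai-4-en-3-one
Conditions: HF·pyridine, THF, 0 → 20 °C
Reagents that add atoms: none
Why: Fluoride desilylation under mildly acidic conditions should free the C8 hydroxyl without forming an alkoxide, so the neighbouring tertiary acetate neither migrates nor is lost and the base-sensitive C1 centre is not exposed.

**Step 14**
Reactants: 18 11-acetoxy-8β-hydroxy-1βH,7αH,10αH-guai-4-en-3-one
Product: 19 11-acetoxy-8β-(2-methylprop-2-enoyloxy)-1βH,7αH,10αH-guai-4-en-3-one (CNP0318307.1)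
Conditions: methacrylic anhydride, DMAP, Et3N, CH2Cl2, 0 → 20 °C
Reagents that add atoms: methacrylic anhydride, C=C(C)C(=O)OC(=O)C(C)=C
Why: DMAP-catalysed acylation (Steglich-type esterification) of the only free hydroxyl with the anhydride should give the methacrylate, with no stereocentre involved.

**Compound list**
1 | 1,4-dioxaspiro[4.5]dec-6-en-8-one (4,4-ethylenedioxycyclohex-2-enone) | O=C1C=CC2(CC1)OCCO2 | starting material
2 | (±)-9-methyl-1,4-dioxaspiro[4.5]dec-6-en-8-one | CC1CC2(OCCO2)C=CC1=O | intermediate
3 | 4,4,5,5-tetramethyl-2-(prop-1-en-2-yl)-1,3,2-dioxaborolane (isopropenylboronic acid pinacol ester) | CC(=C)B1OC(C)(C)C(C)(C)O1 | starting material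
4 | (6R)-9-methyl-6-(prop-1-en-2-yl)-1,4-dioxaspiro[4.5]decan-8-one, both C9 epimers | CC1CC2(OCCO2)[C@H](CC1=O)C(C)=C | intermediate
5 | (6R)-6-(2-hydroxypropan-2-yl)-9-methyl-1,4-dioxaspiro[4.5]decan-8-one, both C9 epimers | CC1CC2(OCCO2)[C@H](CC1=O)C(C)(C)O | intermediate
6 | ethyl vinyl ketone (pent-1-en-3-one) | CCC(=O)C=C | starting material
7 | (6R,9S)-6-(2-hydroxypropan-2-yl)-9-methyl-9-(3-oxopentyl)-1,4-dioxaspiro[4.5]decan-8-one (oxopentyl chain cis to the hydroxyisopropyl group) | CCC(=O)CC[C@@]1(C)CC2(OCCO2)[C@H](CC1=O)C(C)(C)O | intermediate (not isolated)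
8 | cis-fused ketol 8,8-(ethylenedioxy)-5,11-dihydroxy-10-epi-eudesman-3-one (5-hydroxyl cis to the angular methyl; C4 left unassigned, it is lost on dehydration) | CC1C(=O)CC[C@@]2(C)CC3(OCCO3)[C@H](C[C@@]12O)C(C)(C)O | intermediate (not isolated)
9 | 8,8-(ethylenedioxy)-11-hydroxy-10-epi-eudesm-4-en-3-one (side chain 7β, angular methyl 10α) | O=C1CC[C@@]2(C)CC3(OCCO3)[C@H](CC2=C1C)C(C)(C)O | intermediate
10 | 11-hydroxy-10-epi-eudesm-4-ene-3,8-dione | O=C1CC[C@@]2(C)CC(=O)[C@H](CC2=C1C)C(C)(C)O | intermediate
11 | 8β,11-dihydroxy-10-epi-eudesm-4-en-3-one | O=C1CC[C@@]2(C)C[C@@H](O)[C@H](CC2=C1C)C(C)(C)O | intermediate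
12 | 8β-(tert-butyldimethylsilyloxy)-11-hydroxy-10-epi-eudesm-4-en-3-one | O=C1CC[C@@]2(C)C[C@@H](O[Si](C)(C)C(C)(C)C)[C@H](CC2=C1C)C(C)(C)O | intermediate
13 | 11-acetoxy-8β-(tert-butyldimethylsilyloxy)-10-epi-eudesm-4-en-3-one | O=C1CC[C@@]2(C)C[C@@H](O[Si](C)(C)C(C)(C)C)[C@H](CC2=C1C)C(C)(C)OC(C)=O | intermediate
14 | 11-acetoxy-8β-(tert-butyldimethylsilyloxy)-10-epi-eudesma-1,4-dien-3-one | O=C1C=C[C@@]2(C)C[C@@H](O[Si](C)(C)C(C)(C)C)[C@H](CC2=C1C)C(C)(C)OC(C)=O | intermediate
15 | 11-acetoxy-8β-(tert-butyldimethylsilyloxy)-10β-hydroxy-1βH,7αH-guai-4-en-3-one (C10 methyl α) | CC(C)(C)[Si](C)(C)O[C@@H]1C[C@](C)(O)[C@H]2CC(=O)C(C)=C2C[C@@H]1C(C)(C)OC(C)=O | intermediate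
16 | 11-acetoxy-8β-(tert-butyldimethylsilyloxy)-1βH,7αH-guaia-4,9-dien-3-one | CC(C)(C)[Si](C)(C)O[C@@H]1C=C(C)[C@H]2CC(=O)C(C)=C2C[C@@H]1C(C)(C)OC(C)=O | intermediate
17 | 11-acetoxy-8β-(tert-butyldimethylsilyloxy)-1βH,7αH,10αH-guai-4-en-3-one | CC(C)(C)[Si](C)(C)O[C@@H]1C[C@H](C)[C@H]2CC(=O)C(C)=C2C[C@@H]1C(C)(C)OC(C)=O | intermediate
18 | 11-acetoxy-8β-hydroxy-1βH,7αH,10αH-guai-4-en-3-one | O[C@@H]1C[C@H](C)[C@H]2CC(=O)C(C)=C2C[C@@H]1C(C)(C)OC(C)=O | intermediate
19 | (1R,7S,8R,10S)-11-acetoxy-8-(2-methylprop-2-enoyloxy)guai-4-en-3-one (1βH,7αH,10αH; 8β ester) | C=C(C)C(=O)O[C@@H]1C[C@H](C)[C@H]2CC(=O)C(C)=C2C[C@@H]1C(C)(C)OC(C)=O | target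

**Totals**
Total step count: 14. Longest linear sequence: 14 steps (1 to 19).

**Steps most likely to fail**

Step 12. The risk is delivery of hydrogen to the wrong face of C9=C10: the fold of the cyclopentenone makes the α face near C10 concave, and this competes with the β shielding by the C8 and C7 groups. The risk is made worse by any exocyclic olefin from step 11, which lacks the allylic C8 shield, and by slow over-reduction of the enone. The fallback sets out from 16 and replaces surface hydrogenation by radical hydrogen-atom-transfer hydrogenation (Mn(dpm)3 cat., PhSiH3, t-BuOOH, i-PrOH, 20 °C). This passes through the C10 tertiary radical, so stereocontrol rests on product stability rather than on catalyst approach. The more stable epimer is expected to have the methyl trans to C2 across C1–C10 and cis-1,3 to the C8 oxygen, which is the target arrangement. Both olefin regioisomers converge on the same radical, and the tetrasubstituted enone is expected to react more slowly. The fallback returns to the route at 17 and makes no new compound (F0).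

Step 10. The risks are partial acid-promoted loss of the silyl ether during irradiation, diversion of the excited dienone into lumiketone-type and phenolic products, and secondary photolysis of the product on over-irradiation. The fallback sets out from 14, which is desilylated first (HF·pyridine, THF) to 11-acetoxy-8β-hydroxy-10-epi-eudesma-1,4-dien-3-one F1. The free alcohol is then irradiated in aqueous acetic acid at low conversion per pass to 11-acetoxy-8β,10β-dihydroxy-1βH,7αH-guai-4-en-3-one F2, so that nothing acid-labile is present during the photoreaction. Selective silylation of the secondary C8 hydroxyl (TBSOTf, 2,6-lutidine, CH2Cl2, −78 °C; the tertiary C10 hydroxyl does not react) returns to the route at 15.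

Step 4. The risks are insufficient facial selectivity in the Michael addition (the chain entering trans to the C7 group gives the C10 epimer) and base-induced polymerisation of the vinyl ketone. The fallback sets out from 5, which is condensed with (S)-1-phenylethylamine (4 Å molecular sieves, toluene, 80 °C) to the imine (6R)-6-(2-hydroxypropan-2-yl)-9-methyl-N-[(S)-1-phenylethyl]-1,4-dioxaspiro[4.5]decan-8-imine F3. Its secondary enamine tautomer adds to ethyl vinyl ketone 6 under neutral conditions (THF, 40 °C) with the auxiliary reinforcing the substrate preference. Mild hydrolysis (aq AcOH, 20 °C) gives the diketone 7, now isolated, and aldol condensation (NaOMe, MeOH, 60 °C) returns to the route at 9.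

**Further compounds**
F0 | step 12 | none | none
F1 | step 10 | 11-acetoxy-8β-hydroxy-10-epi-eudesma-1,4-dien-3-one | O=C1C=C[C@@]2(C)C[C@@H](O)[C@H](CC2=C1C)C(C)(C)OC(C)=O
F2 | step 10 | 11-acetoxy-8β,10β-dihydroxy-1βH,7αH-guai-4-en-3-one | O[C@@H]1C[C@](C)(O)[C@H]2CC(=O)C(C)=C2C[C@@H]1C(C)(C)OC(C)=O
F3 | step 4 | (6R)-6-(2-hydroxypropan-2-yl)-9-methyl-N-[(S)-1-phenylethyl]-1,4-dioxaspiro[4.5]decan-8-imine | CC1CC2(OCCO2)[C@H](CC1=N[C@@H](C)c1ccccc1)C(C)(C)O
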